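**Plan**

1. Retrosynthesis: both epoxides (C3–C4, C13–C14) are removed last to give a triene. The ten-membered ring is cut at C3=C4 (metathesis), the hydroxy lactone at C8–C17 (Reformatsky), the C6–Cl/C7–O pair via a C6–C7 epoxide to an enone (C6=C7 by olefination), and ring A at C1–C10 and C12–C13.
2. Enabling feature: C10–C11–C12 of ring A, with the C9 oxygen, is the skeleton of a γ-substituted α-methylbutenolide (C12 = lactone carbonyl, C9–O = lactone oxygen), a 1,3-dielectrophile. C13–C14–C1 with C2 is 2-methyl-3-oxobutanenitrile, a 1,3-dinucleophile.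
3. Forward: the butenolide (three steps from a glycidyl ether) and the cyanoketone give ring A in one Michael–Claisen [3+3] operation. The dione is transposed to the C12 allylic alcohol with the C13=C14 alkene, and the nitrile becomes the C2 vinyl carbinol.
4. The chain C8→C4 is then grown from C8 (ketophosphonate, olefination, epoxidation, HCl opening, Reformatsky lactone). Ethylene enyne metathesis and ring-closing metathesis close the ten-membered ring, and a hydroxyl-directed double epoxidation ends the route.
5. Stereochemistry: C9 comes from (R)-glycidyl ether; C10, C11 and C1 from the butenolide in the key step; C12 from a substrate-controlled Luche reduction; C2 from a CBS reduction; C6/C7 from a catalyst-controlled epoxidation and chloride inversion; C8/C17 from C7 through the lactone closure; C3, C4, C13, C14 from the C2 hydroxyl.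

Key step: step 4

Remark: briarane numbering is used throughout: C1 quaternary (methyl C15), C2 carbinol, C3/C4 epoxide, C5 (methylene C16), C6 chloride, C7 lactone O–CH, C8 tertiary carbinol, C9 and C12 acetoxy carbons, C10 ring-fusion CH, C11 (methyl C20), C13/C14 epoxide, C17 (methyl C18), C19 lactone carbonyl. Ring A is the six-membered ring. PMB = 4-methoxybenzyl, TES = triethylsilyl, TBS = tert-butyldimethylsilyl.

Assumption: (R)-glycidyl 4-methoxybenzyl ether, 2-methyl-3-oxobutanenitrile and 3-(trimethylsilyl)prop-2-ynal are taken as commercially available; everything else is a common reagent.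

Step 1
Reactants: 1 (R)-glycidyl 4-methoxybenzyl ether
Product: 2 (R)-1-(4-methoxybenzyloxy)but-3-en-2-ol
Conditions: Me3S+ I−, n-BuLi, THF, −10 → 25 °C
Reagents that add atoms: trimethylsulfonium iodide, C[S+](C)C.[I-]
Why: Corey–Chaykovsky-type opening of the terminal epoxide by dimethylsulfonium methylide followed by elimination of dimethyl sulfide homologates the epoxide to the allylic alcohol without touching the stereocentre (the future C9).

Step 2
Reactants: 2 (R)-1-(4-methoxybenzyloxy)but-3-en-2-ol
Product: 3 (R)-1-(4-methoxybenzyloxy)but-3-en-2-yl methacrylate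
Conditions: methacryloyl chloride, Et3N, DMAP (cat.), CH2Cl2, 0 °C
Reagents that add atoms: methacryloyl chloride, C=C(C)C(Cl)=O
Why: DMAP-catalysed acylation of a secondary alcohol by an acid chloride brings in C11, C12 and the C20 methyl.

Step 3
Reactants: 3 (R)-1-(4-methoxybenzyloxy)but-3-en-2-yl methacrylate
Product: 4 (R)-5-[(4-methoxybenzyloxy)methyl]-3-methylfuran-2(5H)-one
Conditions: second-generation Grubbs catalyst (5 mol %), toluene, 80 °C
Reagents that add atoms: none
Why: Ring-closing metathesis of the methacrylate with the vinyl group, driven by loss of ethylene, should give the trisubstituted butenolide whose ring carbons are C9 to C12.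

Step 4
Reactants: 4 (R)-5-[(4-methoxybenzyloxy)methyl]-3-methylfuran-2(5H)-one; 5 2-methyl-3-oxobutanenitrile
Product: 7 ring A cyanodione, via Michael adduct lactone 6 (not isolated)
Conditions: tBuOK (2.2 equiv), tBuOH–THF, 0 → 45 °C; then 1 M HCl
Reagents that add atoms: none
Why: Proposed new method: the potassium enolate of 5, nucleophilic at the carbon flanked by nitrile and ketone, adds to C10 of butenolide 4 anti to the C9 side chain, and tBuOH protonates the lactone enolate to give the all-trans lactone 6 with the C11 methyl trans to the new C1 substituent. The methyl ketone enolate (C13) of 6 then attacks the lactone carbonyl C12 in a 6-exo-trig Claisen closure of ring A through a 2-oxabicyclo[3.2.1]octane tetrahedral intermediate, which collapses with release of the C9 alkoxide to the 1,3-diketonate, an irreversible sink that pays for the crowded C1–C10 bond. The closest known reaction type is the consecutive Michael–Claisen [3+3] annulation of ketones and acrylates to cyclohexane-1,3-diones; new here is a γ-substituted butenolide as the three-carbon partner, whose stereocentre steers the Michael step and whose lactone is the acyl donor. C10 is fixed by C9 (anti addition to the butenolide face) and C11 by equilibration of the lactone α-carbon. C1 is fixed by a dynamic resolution: the Michael step is reversible under the alkoxide, and the C1 epimer that puts the small nitrile axial and the methyl equatorial in the chair of the bicyclic transition state (the nitrile has a far smaller A value than methyl) should cyclise faster, which gives the target arrangement with the C1 methyl, the C10 side chain and the C11 methyl on one face. The step needs the doubly activated C–H of 5 to act as Michael donor and only its methyl group as Claisen donor, which the acidities and the lack of any other enolisable acyl group secure.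

Step 5
Reactants: 7 ring A cyanodione
Product: 8 C12 methyl enol ether (vinylogous ester with the C14 ketone)
Conditions: MeOH, TsOH·H2O (5 mol %), 3 Å molecular sieves, 25 °C
Reagents that add atoms: methanol, CO
Why: Acid-catalysed enol etherification of the 1,3-dione (first half of a Stork–Danheiser transposition) is expected to go through the less hindered C12 carbonyl, remote from the quaternary C1, so that the carbonyl left is C14.

Step 6
Reactants: 8 C12 methyl enol ether
Product: 10 ring A enone (C12 ketone with C13=C14), via methoxy allylic alcohol 9 (not isolated)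
Conditions: NaBH4, CeCl3·7H2O, MeOH–THF, −20 °C; then 1 M HCl, THF, 0 °C
Reagents that add atoms: water, O
Why: Luche 1,2-reduction of the vinylogous ester carbonyl and acid hydrolysis of the enol ether with loss of water (Stork–Danheiser transposition) should give the 4,4-disubstituted cyclohexenone with the alkene at C13=C14, the nitrile being inert to NaBH4.

Step 7
Reactants: 10 ring A enone
Product: 11 ring A allylic alcohol (9,12-diol nitrile)
Conditions: NaBH4, CeCl3·7H2O, MeOH, −78 °C; dilute HCl work-up
Reagents that add atoms: none
Why: Luche reduction; hydride should add to the C12 carbonyl from the face that carries only the remote nitrile, opposite the C1 methyl, the C10 side chain and the C11 methyl, so that the new C12 hydroxyl is cis to the C11 methyl as in the target.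

Step 8
Reactants: 11 ring A allylic alcohol
Product: 12 9,12-bis(triethylsilyl) ether
Conditions: TESOTf, 2,6-lutidine, CH2Cl2, −78 → 0 °C
Reagents that add atoms: triethylsilyl trifluoromethanesulfonate, CC[Si](CC)(CC)OS(=O)(=O)C(F)(F)F
Why: Silylation of both secondary alcohols with the silyl triflate protects them for the hydride, Grignard and oxidation steps on C2.

Step 9
Reactants: 12 9,12-bis(triethylsilyl) ether
Product: 13 C2 aldehyde
Conditions: iBu2AlH, toluene, −78 → −20 °C; then aq. potassium sodium tartrate
Reagents that add atoms: water, O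
Why: Partial reduction of the nitrile by iBu2AlH to the iBu2Al–imine adduct and its hydrolysis should give the neopentyl aldehyde, the silyl and PMB ethers being inert.

Step 10
Reactants: 13 C2 aldehyde
Product: 14 C2 vinyl carbinol (both C2 epimers)
Conditions: CH2=CHMgBr, THF, −78 → 0 °C; aq. NH4Cl
Reagents that add atoms: vinylmagnesium bromide, C=C[Mg]Br
Why: Grignard 1,2-addition brings in C3; the C2 configuration is not relied on here and is set in steps 11 and 12.

Step 11
Reactants: 14 C2 vinyl carbinol
Product: 15 C2 vinyl ketone
Conditions: Dess–Martin periodinane, NaHCO3, CH2Cl2, 0 → 25 °C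
Reagents that add atoms: none
Why: Dess–Martin oxidation of the allylic alcohol converges both C2 epimers on one enone.

Step 12
Reactants: 15 C2 vinyl ketone
Product: 16 C2 allylic alcohol (C2 as in the target)
Conditions: (S)-2-methyl-CBS-oxazaborolidine (20 mol %), catecholborane, toluene, −78 °C
Reagents that add atoms: none
Why: Corey–Bakshi–Shibata reduction is reagent-controlled: with the tertiary C1 as the large group and vinyl as the small one, the (S)-catalyst should deliver hydride in the sense that gives (R)-1-phenylethanol from acetophenone, which is the C2 configuration of the target, and catecholborane at −78 °C leaves the alkenes alone.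

Step 13
Reactants: 16 C2 allylic alcohol
Product: 17 C2 TBS ether
Conditions: TBSOTf, 2,6-lutidine, CH2Cl2, 0 °C
Reagents that add atoms: tert-butyldimethylsilyl trifluoromethanesulfonate, CC(C)(C)[Si](C)(C)OS(=O)(=O)C(F)(F)F
Why: Silyl triflate silylation of the hindered neopentyl alcohol gives a robust ether that can outlast the two TES groups.

Step 14
Reactants: 17 C2 TBS ether
Product: 18 9,12-diol
Conditions: HF·pyridine, pyridine, THF, 0 °C
Reagents that add atoms: none
Why: Fluoride cleavage is selective for the two triethylsilyl ethers over the bulkier TBS ether at the neopentyl C2.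

Step 15
Reactants: 18 9,12-diol
Product: 19 9,12-diacetate
Conditions: Ac2O, pyridine, DMAP (cat.), CH2Cl2, 25 °C
Reagents that add atoms: acetic anhydride, CC(=O)OC(C)=O
Why: DMAP-catalysed acetylation installs the two acetates of the target while C2 stays silylated, and every later step tolerates acetates.

Step 16
Reactants: 19 9,12-diacetate
Product: 20 C8 primary alcohol
Conditions: DDQ, CH2Cl2–pH 7 buffer, 0 °C
Reagents that add atoms: none
Why: Oxidative cleavage of the electron-rich PMB ether by DDQ frees the C8 alcohol under neutral conditions that should not move the neighbouring acetate.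

Step 17
Reactants: 20 C8 primary alcohol
Product: 21 C8 aldehyde
Conditions: Dess–Martin periodinane, NaHCO3, CH2Cl2, 0 °C
Reagents that add atoms: none
Why: Buffered Dess–Martin oxidation gives the α-acetoxy aldehyde without epimerising C9.

Step 18
Reactants: 21 C8 aldehyde
Product: 22 C7 β-ketophosphonate
Conditions: (MeO)2P(O)CHN2, SnCl2 (20 mol %), CH2Cl2, 25 °C
Reagents that add atoms: dimethyl (diazomethyl)phosphonate, COP(=O)(OC)C=[N+]=[N-]
Why: Roskamp homologation (SnCl2-promoted addition of the diazo phosphonate to the aldehyde, 1,2-hydride shift, loss of N2) turns the aldehyde into the C8 ketone with C7 as the phosphonate carbon under non-basic conditions.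

Step 19
Reactants: 22 C7 β-ketophosphonate; 23 3-(trimethylsilyl)prop-2-ynal
Product: 24 (E)-enynone (C8 ketone with C6=C7)
Conditions: LiCl, iPr2NEt, MeCN, 0 → 25 °C
Reagents that add atoms: none
Why: Horner–Wadsworth–Emmons olefination under Masamune–Roush conditions should give the (E)-enone and is mild enough to keep the α-acetoxy C9 centre.

Step 20
Reactants: 24 (E)-enynone
Product: 25 trans-6,7-epoxy ketone (6R,7S)
Conditions: La(OiPr)3 (10 mol %), (R)-BINOL (10 mol %), Ph3As=O (10 mol %), tBuOOH (decane), 4 Å molecular sieves, THF, 25 °C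
Reagents that add atoms: tert-butyl hydroperoxide, CC(C)(C)OO
Why: Catalytic asymmetric nucleophilic (Weitz–Scheffer-type) epoxidation of the enone is reagent-controlled, the La(OiPr)3–(R)-BINOL–Ph3As=O catalyst being expected to give the (αS,βR) epoxide that sets C7 and the epoxide carbon C6, and the nucleophilic peroxide ignores the other alkenes.

Step 21
Reactants: 25 trans-6,7-epoxy ketone
Product: 26 6-chloro-7-hydroxy ketone
Conditions: HCl (4 M in dioxane, 1.2 equiv), CH2Cl2, −40 °C
Reagents that add atoms: hydrogen chloride, Cl
Why: Acid-mediated epoxide opening; chloride should attack the protonated epoxide with inversion at the propargylic C6, which carries positive charge better than the α-keto C7, giving the anti chlorohydrin with C6–Cl and C7–OH as in the target.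

Step 22
Reactants: 26 6-chloro-7-hydroxy ketone
Product: 27 7-O-(2-bromopropanoyl) ester
Conditions: 2-bromopropanoyl bromide, pyridine, CH2Cl2, −40 → −20 °C
Reagents that add atoms: 2-bromopropanoyl bromide, CC(Br)C(Br)=O
Why: Acylation of the C7 hydroxyl by the acid bromide with a weak base at low temperature avoids β-elimination of HCl; the bromine-bearing carbon is a mixture of epimers, which is of no consequence.

Step 23
Reactants: 27 7-O-(2-bromopropanoyl) ester
Product: 28 hydroxy lactone
Conditions: Zn dust (activated with Me3SiCl), THF, 0 → 25 °C; aq. NH4Cl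
Reagents that add atoms: none
Why: Intramolecular Reformatsky reaction: the bromozinc enolate adds to the adjacent C8 ketone (5-exo-trig) to close the γ-lactone, and the chelated transition state should place the C9 substituent trans to the C6 side chain on the new ring and the epimerisable C17 methyl trans to C9 (cis to the new C8 hydroxyl), the more stable arrangement.

Step 24
Reactants: 28 hydroxy lactone
Product: 29 terminal alkyne with free C2 hydroxyl
Conditions: Bu4NF, AcOH (1:1), THF, 0 → 25 °C
Reagents that add atoms: none
Why: Buffered fluoride cleaves the C2 silyl ether and the alkynyl C–Si bond in one operation without harming the acetates, the lactone or the chloride.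

Step 25
Reactants: 29 terminal alkyne with free C2 hydroxyl
Product: 30 2-substituted buta-1,3-diene
Conditions: second-generation Hoveyda–Grubbs catalyst (10 mol %), ethylene (1 atm), toluene, 60 °C
Reagents that add atoms: ethylene, C=C
Why: Cross enyne metathesis of the terminal alkyne with ethylene should give the 2-substituted butadiene (C4=CH2 and C5=C16), the ethylene atmosphere suppressing reaction at the C2 vinyl group.

Step 26
Reactants: 30 2-substituted buta-1,3-diene
Product: 31 briarane triene (3Z and 5(16) and 13-ene)
Conditions: second-generation Grubbs catalyst (15 mol %), toluene (1 mM), 80 °C, argon sparge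
Reagents that add atoms: none
Why: Ring-closing metathesis between the C2 vinyl group and the monosubstituted end of the diene closes the ten-membered ring with loss of ethylene; the (Z)-C3=C4 alkene is the strain-favoured geometry in a ten-membered ring, and the 1,1-disubstituted C5=C16 and the ring A alkene should not take part.

Step 27
Reactants: 31 briarane triene
Product: 32 CNP0379630.2
Conditions: VO(acac)2 (10 mol %), tBuOOH (decane, 4 equiv), CH2Cl2, 0 → 25 °C
Reagents that add atoms: tert-butyl hydroperoxide, CC(C)(C)OO
Why: VO(acac)2-catalysed hydroxyl-directed epoxidation: the C2 hydroxyl should deliver oxygen to the allylic (Z)-C3=C4 alkene on the face cis to the hydroxyl (as medium-ring allylic alcohols do) and to the homoallylic C13=C14 alkene on the face of the C1–C2 bond, which is also opposite the C1 methyl and the C12 acetate, while the chlorine-deactivated C5=C16 alkene has no directing group in reach.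

**Compound list**

1 | (R)-glycidyl 4-methoxybenzyl ether | COc1ccc(COC[C@H]2CO2)cc1 | starting material
2 | (R)-1-(4-methoxybenzyloxy)but-3-en-2-ol | C=C[C@@H](O)COCc1ccc(OC)cc1 | intermediate
3 | (R)-1-(4-methoxybenzyloxy)but-3-en-2-yl methacrylate | C=C(C)C(=O)O[C@H](C=C)COCc1ccc(OC)cc1 | intermediate
4 | (R)-5-[(4-methoxybenzyloxy)methyl]-3-methylfuran-2(5H)-one (ring carbons = C9 to C12) | CC1=C[C@H](COCc2ccc(OC)cc2)OC1=O | intermediate
5 | 2-methyl-3-oxobutanenitrile | CC(=O)C(C)C#N | starting material
6 | Michael adduct lactone: all-trans 4-(2-cyano-3-oxobutan-2-yl)-3-methyl-5-(PMB-oxymethyl)dihydrofuran-2-one, C1 epimers in equilibrium | CC(=O)C(C)(C#N)[C@@H]1[C@@H](C)C(=O)O[C@H]1COCc1ccc(OC)cc1 | intermediate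
7 | ring A cyanodione: 6-[(1R)-1-hydroxy-2-(PMB-oxy)ethyl]-1,5-dimethyl-2,4-dioxocyclohexane-1-carbonitrile; 1-methyl, 5-methyl and side chain on one face | N#C[C@]1(C)[C@H]([C@@H](C)C(=O)CC1=O)[C@@H](O)COCc1ccc(OC)cc1 | intermediate
8 | C12 methyl enol ether: 4-methoxy-2-oxocyclohex-3-ene analogue of 7 | N#C[C@]1(C)[C@H]([C@@H](C)C(OC)=CC1=O)[C@@H](O)COCc1ccc(OC)cc1 | intermediate
9 | methoxy allylic alcohol: 2-hydroxy-4-methoxycyclohex-3-ene analogue (C14 carbinol, either epimer) | N#C[C@]1(C)[C@H]([C@@H](C)C(OC)=CC1O)[C@@H](O)COCc1ccc(OC)cc1 | intermediate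
10 | ring A enone: 6-[(1R)-1-hydroxy-2-(PMB-oxy)ethyl]-1,5-dimethyl-4-oxocyclohex-2-ene-1-carbonitrile | N#C[C@]1(C)[C@H]([C@@H](C)C(=O)C=C1)[C@@H](O)COCc1ccc(OC)cc1 | intermediate
11 | ring A allylic alcohol: 4-hydroxy analogue of 10, C12 hydroxyl cis to the C11 methyl | N#C[C@]1(C)[C@H]([C@@H](C)[C@@H](O)C=C1)[C@@H](O)COCc1ccc(OC)cc1 | intermediate
12 | 9,12-bis(triethylsilyl) ether of 11 | N#C[C@]1(C)[C@H]([C@@H](C)[C@@H](O[Si](CC)(CC)CC)C=C1)[C@@H](O[Si](CC)(CC)CC)COCc1ccc(OC)cc1 | intermediate
13 | C2 aldehyde (cyclohex-2-ene-1-carbaldehyde) | O=C[C@]1(C)[C@H]([C@@H](C)[C@@H](O[Si](CC)(CC)CC)C=C1)[C@@H](O[Si](CC)(CC)CC)COCc1ccc(OC)cc1 | intermediate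
14 | C2 vinyl carbinol, both C2 epimers | C=CC(O)[C@]1(C)[C@H]([C@@H](C)[C@@H](O[Si](CC)(CC)CC)C=C1)[C@@H](O[Si](CC)(CC)CC)COCc1ccc(OC)cc1 | intermediate
15 | C2 vinyl ketone | C=CC(=O)[C@]1(C)[C@H]([C@@H](C)[C@@H](O[Si](CC)(CC)CC)C=C1)[C@@H](O[Si](CC)(CC)CC)COCc1ccc(OC)cc1 | intermediate
16 | C2 allylic alcohol, C2 as in the target | C=C[C@@H](O)[C@]1(C)[C@H]([C@@H](C)[C@@H](O[Si](CC)(CC)CC)C=C1)[C@@H](O[Si](CC)(CC)CC)COCc1ccc(OC)cc1 | intermediate
17 | C2 TBS ether, 9,12-bis-TES ether | C=C[C@@H](O[Si](C)(C)C(C)(C)C)[C@]1(C)[C@H]([C@@H](C)[C@@H](O[Si](CC)(CC)CC)C=C1)[C@@H](O[Si](CC)(CC)CC)COCc1ccc(OC)cc1 | intermediate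
18 | 9,12-diol, C2 TBS ether | C=C[C@@H](O[Si](C)(C)C(C)(C)C)[C@]1(C)[C@H]([C@@H](C)[C@@H](O)C=C1)[C@@H](O)COCc1ccc(OC)cc1 | intermediate
19 | 9,12-diacetate, C8 PMB ether | C=C[C@@H](O[Si](C)(C)C(C)(C)C)[C@]1(C)[C@H]([C@@H](C)[C@@H](OC(C)=O)C=C1)[C@@H](OC(C)=O)COCc1ccc(OC)cc1 | intermediate
20 | C8 primary alcohol | C=C[C@@H](O[Si](C)(C)C(C)(C)C)[C@]1(C)[C@H]([C@@H](C)[C@@H](OC(C)=O)C=C1)[C@@H](OC(C)=O)CO | intermediate
21 | C8 aldehyde | C=C[C@@H](O[Si](C)(C)C(C)(C)C)[C@]1(C)[C@H]([C@@H](C)[C@@H](OC(C)=O)C=C1)[C@@H](OC(C)=O)C=O | intermediate
22 | C7 β-ketophosphonate (C8 ketone, dimethyl phosphonate on C7) | C=C[C@@H](O[Si](C)(C)C(C)(C)C)[C@]1(C)[C@H]([C@@H](C)[C@@H](OC(C)=O)C=C1)[C@@H](OC(C)=O)C(=O)CP(=O)(OC)OC | intermediate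
23 | 3-(trimethylsilyl)prop-2-ynal | C[Si](C)(C)C#CC=O | starting material
24 | (E)-enynone (C8 ketone, C6=C7, silylated C4≡C5) | C=C[C@@H](O[Si](C)(C)C(C)(C)C)[C@]1(C)[C@H]([C@@H](C)[C@@H](OC(C)=O)C=C1)[C@@H](OC(C)=O)C(=O)/C=C/C#C[Si](C)(C)C | intermediate
25 | trans-6,7-epoxy ketone (6R,7S) | C=C[C@@H](O[Si](C)(C)C(C)(C)C)[C@]1(C)[C@H]([C@@H](C)[C@@H](OC(C)=O)C=C1)[C@@H](OC(C)=O)C(=O)[C@H]2O[C@@H]2C#C[Si](C)(C)C | intermediate
26 | 6-chloro-7-hydroxy ketone (anti chlorohydrin) | C=C[C@@H](O[Si](C)(C)C(C)(C)C)[C@]1(C)[C@H]([C@@H](C)[C@@H](OC(C)=O)C=C1)[C@@H](OC(C)=O)C(=O)[C@@H](O)[C@H](C#C[Si](C)(C)C)Cl | intermediate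
27 | 7-O-(2-bromopropanoyl) ester, epimers at the CHBr carbon | C=C[C@@H](O[Si](C)(C)C(C)(C)C)[C@]1(C)[C@H]([C@@H](C)[C@@H](OC(C)=O)C=C1)[C@@H](OC(C)=O)C(=O)[C@@H](OC(=O)C(C)Br)[C@H](C#C[Si](C)(C)C)Cl | intermediate
28 | hydroxy lactone (C8 tertiary alcohol, C17 methyl, C7–O–C19 lactone) | C=C[C@@H](O[Si](C)(C)C(C)(C)C)[C@]1(C)[C@H]([C@@H](C)[C@@H](OC(C)=O)C=C1)[C@@H](OC(C)=O)[C@]2(O)[C@@H](C)C(=O)O[C@H]2[C@H](C#C[Si](C)(C)C)Cl | intermediate
29 | terminal alkyne with free C2 hydroxyl | C=C[C@@H](O)[C@]1(C)[C@H]([C@@H](C)[C@@H](OC(C)=O)C=C1)[C@@H](OC(C)=O)[C@]2(O)[C@@H](C)C(=O)O[C@H]2[C@H](C#C)Cl | intermediate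
30 | 2-substituted buta-1,3-diene (ring-closing precursor) | C=C[C@@H](O)[C@]1(C)[C@H]([C@@H](C)[C@@H](OC(C)=O)C=C1)[C@@H](OC(C)=O)[C@]2(O)[C@@H](C)C(=O)O[C@H]2[C@H](C(=C)C=C)Cl | intermediate
31 | briarane triene: (3Z)-3,5(16),13-triene, 2,8-diol, 9,12-diacetate, 6-chloride | C=C1/C=C\[C@@H](O)[C@]2(C)[C@H]([C@@H](C)[C@@H](OC(C)=O)C=C2)[C@@H](OC(C)=O)[C@]2(O)[C@@H](C)C(=O)O[C@H]2[C@H]1Cl | intermediate
32 | CNP0379630.2 | C=C1[C@H]2O[C@H]2[C@@H](O)[C@]2(C)[C@H]([C@@H](C)[C@@H](OC(C)=O)[C@@H]3O[C@@H]32)[C@@H](OC(C)=O)[C@]2(O)[C@@H](C)C(=O)O[C@H]2[C@H]1Cl | target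

**Step count and risks**

Total step count: 27. Longest linear sequence: 27 steps (from 1; compounds 5 and 23 enter as purchased reactants).

Steps most likely to fail:

Step 4 (bears the label). What may go wrong: incomplete equilibration of the C1 epimers before ring closure, so that the quaternary centre is set with poor selectivity, or loss of configuration at C9 by γ-deprotonation of the butenolide that the retro-Michael step regenerates. Fallback (known chemistry), from 4 and 5 back to 7: the Michael addition is run alone with K2CO3 in MeCN at 0 °C, where no Claisen closure takes place. The adduct with the target configuration at C1, Michael adduct lactone F1, is separated from its C1 epimer, which is returned to the same conditions and re-equilibrated. F1 is then closed by intramolecular Claisen acylation through its kinetic methyl ketone enolate (LiN(SiMe3)2, THF, −78 °C), where no retro-Michael can scramble C1, and the route is rejoined at 7.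

Step 26. What may go wrong: oligomerisation through the unhindered diene end in place of ring closure, stalling at the conjugated ruthenium vinylcarbene, or closure to the (E)-alkene. Fallback, from 29 back to 31: the ring is closed one step earlier by a different event, ring-closing enyne metathesis. Compound 29 with the second-generation Grubbs catalyst in dilute toluene without ethylene should form the alkylidene at the C2 vinyl group, which adds to the alkyne terminus in the endo mode and so builds C3=C4 and the C5 methylene in one ring-forming step. This gives 31 directly, with no compound outside the list (none F0).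

Step 21. What may go wrong: attack of chloride at the α-keto carbon C7 in place of C6, loss of configuration at C6 through a propargylic cation, or β-elimination of HCl from the hydroxy ketone during the acylation of step 22. Fallback, from 25 back to 27: chloroacylation of the epoxide. 2-Bromopropanoyl chloride with catalytic ZnCl2 O-acylates the epoxide, and chloride opens the acyloxonium ion at the propargylic carbon with inversion. This gives 27 in one step and never exposes a free β-chloro-α-hydroxy ketone to base; no compound outside the list is formed (none F0).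

Further compounds
F1 | step 4 | Michael adduct lactone, single C1 epimer of the target series: (3R,4S,5R-type all-trans) 4-(2-cyano-3-oxobutan-2-yl)-3-methyl-5-(PMB-oxymethyl)dihydrofuran-2-one | CC(=O)[C@](C)(C#N)[C@@H]1[C@@H](C)C(=O)O[C@H]1COCc1ccc(OC)cc1
F0 | step 26 | none | none
F0 | step 21 | none | none
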